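## Structural features

The target is a flavanone, (2S)-5,7-dihydroxy-2-(4-hydroxy-3-methoxyphenyl)-8-(3-methylbut-2-enyl)chroman-4-one. Benzene ring A is fused through C4a and C8a to the dihydropyranone ring C (O1, C2, C3, C4 ketone), and ring B, a guaiacyl group, sits on C2. Ring A carries hydroxyls at C5 and C7 and the prenyl chain at C8, the carbon next to C8a and therefore next to O1; C6 is unsubstituted. C2 is the only stereocentre (S) and has no stereogenic neighbour, so its configuration cannot be relayed from the substrate. The C2–O1 bond is fragile: base opens ring C to the chalcone, and strong acid can ionise it because ring B is para-oxygenated; either event racemises C2. The prenyl alkene excludes hydrogenolytic deprotection and, under strong acid, closes onto a neighbouring free hydroxyl to a dimethylchroman; ring A is also strongly nucleophilic at C6. The real difficulty is twofold: setting and keeping C2, and placing the prenyl at C8 rather than C6, positions that differ only in which oxygen ortho to C4a becomes O1. The key step exploits the fact that O1–C2 and C3–C4 flank the C3H2–C2H(aryl) unit: that unit is the vinyl group of a 4-oxygenated styrene, and O1–C8a–C4a–C4 is the heterodiene of an ortho-quinone methide whose methide carbon is the formyl carbon of a salicylaldehyde.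

## Logic of the disconnections

**13 ⇒ 12.** The three phenolic O–H bonds are exchanged for O–Si bonds. The phenols must be masked during the acid-mediated ring construction and the oxidation, and silyl groups can be removed without strong acid, hydrogen or free base. Nothing is gained in skeleton, but every operation that threatens C2 or the prenyl group is moved ahead of the unmasking. The forward step must be buffered so that no phenoxide of 13 persists.

**12 ⇒ 11 ⇒ 10.** The C4 carbonyl is taken back to the C4 alcohol and then to the C4 methyl ether (a C4–O exchange). The cut is dictated by the ring-forming step, which delivers C4 from an aldehyde carbon at the ether oxidation level. The gain is that C4 and C2 both come out of one cycloaddition. The forward steps must ionise C4–O without touching C2–O1, and must oxidise a benzylic alcohol while sparing the prenyl alkene and three electron-rich rings.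

**10 ⇒ 4 + 6 + 7 (through 8 and 9).** C3–C4 and O1–C2 are cut. These two bonds flank the only two-carbon unit of ring C, so the cut removes the ring and the stereocentre together and divides the molecule into a ring A part and a ring B part of similar size. The forward step must give facial control at C2 from a chiral acid, correct polarity matching, and preference for the styrene over every other nucleophile present.

**4 ⇒ 3 ⇒ 1 + 2.** Two O–Si bonds are removed, then the ring–CH2 bond of the prenyl chain is cut. The C-alkylation site is unambiguous because the two open ring carbons of 1 are equivalent. The demand is on the protection: the hydroxyl between formyl and prenyl must stay free, since it becomes O1 and so fixes the prenyl at C8. The alkylation must favour carbon over oxygen and stop at one chain.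

**6 ⇒ 5.** One O–Si bond is cut. The vinyl group is bought, so no olefination is needed. The protecting group has to keep the para oxygen a good donor, which it does.

## Other disconnections considered

**Alternative 1:** The cut is at C8–C8a and C4a–C5, so ring A is built last on an intact, already chiral ring C.
- Forward key step: the diene A2 (1-methoxy-7-methyl-1,3-bis(trimethylsilyloxy)octa-1,3,6-triene) would add across C5=C6 of the (S)-sulfinyl dihydropyranone A1. Its prenyl-bearing nucleophilic terminus bonds to C6 of A1 (later C8a). Loss of the sulfinyl group and of a silyl methyl ether would aromatise ring A to A3, the 4'-methoxymethyl ether of the target.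
- In favour: the prenyl position is fixed by C–C bond formation with no phenol differentiation, which is better than the chosen plan. C2 would come from a mature asymmetric hetero-Diels–Alder construction of the pyranone, which is better in certainty. C4 is a ketone throughout and ring A emerges with free phenols, which is better in redox and protecting-group economy.
- Against: the 2π partner is a vinylogous ester and a reluctant dienophile even with the sulfoxide. The new C8–C8a bond joins a substituted diene terminus to an oxygen-bearing carbon. A2 is hydrolytically sensitive. The last step would be acidic removal of a methoxymethyl ether next to a prenyl group and an ionisable C2–O1 bond.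
- Comparison: on structure it avoids the regiochemical and oxidation-level problems of the chosen plan. On mechanism its hindered cycloaddition is as unproven as the catalyst pairing of the chosen plan. On step economy it needs about nine steps with a longest linear sequence near six, against seven and six: equal in linear length, longer in total.

**Alternative 2:** The cut is at C2–C3.
- Forward key step: the diazoketone A4 would be decomposed by dirhodium tetrakis(N-phthaloyl-tert-leucinate) of the required handedness. The carbene would insert into the benzylic ether C–H bond, closing ring C and giving A5, which is identical with 12.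
- In favour: the flavanone oxidation level is reached directly, which is better than the chosen plan (no counterpart of steps 5 and 6). The C–H bond is doubly activated. Convergence is equal, since ring B arrives by etherification.
- Against: a carbene flanked by an aryl ether oxygen can form an oxonium ylide and undergo a 1,2-shift to a benzofuranone. Addition to the electron-rich rings and cyclopropanation of the prenyl alkene are further leaks. Acceptor-only carbenes usually transmit chirality less well than donor–acceptor carbenes. A4 requires alkylation of the hindered chelated hydroxyl, so the phenol differentiation of the chosen plan is not avoided (equal), and it requires diazomethane chemistry on a hindered benzoic acid.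
- Comparison: equal in that enantiocontrol rests on an untested catalyst–substrate pair; better in redox economy; worse in chemoselectivity and in step count (about ten).

**Alternative 3:** The cut is at C4a–C4, C4–C3 and O1–C2.
- Forward key step: PdCl2(PPh3)2 with diethylamine would couple the iodophenol A6, carbon monoxide A7 and the arylacetylene A8 to an ynone. This would close through oxygen to the flavone A9.
- In favour: this is the most robust ring assembly of the four. It is fully convergent (equal), passes through no acid-labile intermediate and carries C4 as a ketone, which is better than the chosen plan on robustness.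
- Against: C2 is trigonal in A9. The stereocentre would still have to be made by enantioselective conjugate reduction of a 2-arylchromone, a narrow field, while sparing the prenyl alkene and the ketone. Five-membered closure to an aurone competes. The iodine of A6 must be placed ortho to the one free hydroxyl.
- Comparison: better on the ring-forming step, worse on the stereochemical step, which is moved to a later and less secure reaction, and longer (about ten steps).

Key step: step 4

**Remarks before the steps**

- Structure check: C2 of the target is S. In the cis cycloadduct C2 is S and C4 is S. No correction of constitution or configuration was needed.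
- Design change: the phenols are protected as tert-butyldimethylsilyl (TBS) ethers and not as acetal-type ethers. Acetal ethers can exchange in the acetalising medium of the key step and need strong acid for removal, which endangers the prenyl group and C2. Bulky silyl groups also flank C6 and hinder Friedel–Crafts attack there.
- Catalyst: step 4 is written for the enantiomer that gives the (2S) series.
- Assumption: 11 is treated as a mixture of C4 epimers, because C4 passes through a planar cation and is oxidised in the next step.

## Steps

**Step 1**
Reactants: 1 2,4,6-trihydroxybenzaldehyde; 2 prenyl bromide (1-bromo-3-methylbut-2-ene)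
Product: 3 2,4,6-trihydroxy-3-(3-methylbut-2-en-1-yl)benzaldehyde
Conditions: 2 (0.9 equiv), 10% aq. KOH (1.0 equiv), 0 °C → rt; then dilute HCl to pH 4
Reagents that add atoms: none
Why: C-alkylation of a phloroglucinol phenoxide (SN2 at the primary allylic bromide); water solvates the phenoxide oxygen and favours attack through the ring carbon between two oxygens, the two open carbons are equivalent, and sub-stoichiometric 2 limits double alkylation.

**Step 2**
Reactants: 3 2,4,6-trihydroxy-3-(3-methylbut-2-en-1-yl)benzaldehyde
Product: 4 2-hydroxy-4,6-bis(tert-butyldimethylsilyloxy)-3-(3-methylbut-2-en-1-yl)benzaldehyde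
Conditions: TBSCl (2.1 equiv), imidazole (4.5 equiv), DMF, 0 °C → rt
Reagents that add atoms: tert-butyldimethylsilyl chloride, CC(C)(C)[Si](C)(C)Cl
Why: Phenol silylation; the para hydroxyl reacts first, and of the two ortho hydroxyls the one flanked by hydrogen is silylated, while the one buttressed by the prenyl group and locked in the hydrogen bond to the formyl oxygen should remain free.

**Step 3**
Reactants: 5 2-methoxy-4-vinylphenol
Product: 6 tert-butyl(2-methoxy-4-vinylphenoxy)dimethylsilane
Conditions: TBSCl (1.1 equiv), imidazole (2.2 equiv), CH2Cl2, 0 °C → rt
Reagents that add atoms: tert-butyldimethylsilyl chloride, CC(C)(C)[Si](C)(C)Cl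
Why: Standard silylation of an unhindered phenol; the silyl ether keeps the para oxygen a strong donor and removes the free phenol that would otherwise react with the orthoformate.

**Step 4**
Reactants: 4 2-hydroxy-4,6-bis(tert-butyldimethylsilyloxy)-3-(3-methylbut-2-en-1-yl)benzaldehyde; 6 tert-butyl(2-methoxy-4-vinylphenoxy)dimethylsilane; 7 trimethyl orthoformate
Product: 10 (2S,4S)-5,7-bis(tert-butyldimethylsilyloxy)-2-[4-(tert-butyldimethylsilyloxy)-3-methoxyphenyl]-4-methoxy-8-(3-methylbut-2-en-1-yl)chromane (2,4-cis), via dimethyl acetal 8 (not isolated), via methoxy ortho-quinone methide 9 (not isolated)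
Conditions: 6 (2.0 equiv), 7 (1.5 equiv), 3,3'-bis(2,4,6-triisopropylphenyl)-1,1'-binaphthyl-2,2'-diyl N-triflylphosphoramide (5 mol %, its enantiomer chosen for (2S,4S)-10), CH2Cl2, −40 → −10 °C
Reagents that add atoms: none
Why: Proposed new method: acid-catalysed acetal exchange with 7 gives 8, which ionises to the O-methyl oxocarbenium ion (protonated 9), held as a contact ion pair with the chiral phosphoramidate that also hydrogen-bonds the free phenol. The CH2 terminus of 6 attacks the methide carbon (C3–C4), and the benzylic cation at C2, stabilised by the para silyloxy group, is captured by the phenol oxygen (O1–C2); ring C therefore closes in an asynchronous inverse-demand hetero-[4+2] mode whose stepwise limit is six-membered capture of a cation by O1. The closest known reactions are the achiral acid-catalysed union of salicylaldehydes, orthoformates and styrenes to cis-4-alkoxy-2-arylchromans, and the chiral N-triflylphosphoramide-catalysed [4+2] of styrenes with ortho-quinone methides from ortho-hydroxybenzyl alcohols; merging the two on an acetal-derived methide is the untested element. C2 is set by the catalyst, whose anion, bound at O1–H, should shield one face of the styrene as O1–C2 forms. C4 is set relative to C2 by the endo-type approach (aryl and methoxy cis) and is erased later. Regiochemistry follows from the polarity of the styrene, and O1 can only be the oxygen beside the prenyl group because it is the sole free phenol, which places the prenyl at C8. Chemoselectivity requires the acetal to ionise before the prenyl alkene is protonated (low temperature, far more basic acetal) and the styrene to outcompete ring A as nucleophile (excess 6, bulky silyl ethers flanking the open ring carbon).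

**Step 5**
Reactants: 10 (2S,4S)-5,7-bis(tert-butyldimethylsilyloxy)-2-[4-(tert-butyldimethylsilyloxy)-3-methoxyphenyl]-4-methoxy-8-(3-methylbut-2-en-1-yl)chromane
Product: 11 (2S)-5,7-bis(tert-butyldimethylsilyloxy)-2-[4-(tert-butyldimethylsilyloxy)-3-methoxyphenyl]-8-(3-methylbut-2-en-1-yl)chroman-4-ol (C4 epimers)
Conditions: PPTS (0.2 equiv), THF–H2O (4:1), 0.02 M, rt; crude product taken on
Reagents that add atoms: water, O
Why: SN1 solvolysis: the C4 ether ionises under weak acid to a benzylic cation stabilised by three ring oxygens and is captured by water in large excess; C2–O1 is not involved, so C2 should be retained, and aryl silyl ethers and the prenyl alkene tolerate PPTS.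

**Step 6**
Reactants: 11 (2S)-5,7-bis(tert-butyldimethylsilyloxy)-2-[4-(tert-butyldimethylsilyloxy)-3-methoxyphenyl]-8-(3-methylbut-2-en-1-yl)chroman-4-ol
Product: 12 (S)-5,7-bis(tert-butyldimethylsilyloxy)-2-[4-(tert-butyldimethylsilyloxy)-3-methoxyphenyl]-8-(3-methylbut-2-en-1-yl)chroman-4-one
Conditions: Dess–Martin periodinane (1.5 equiv), NaHCO3 (5 equiv), CH2Cl2, 0 °C → rt
Reagents that add atoms: none
Why: Dess–Martin oxidation of a secondary benzylic alcohol under buffered, non-basic conditions; both C4 epimers converge on the ketone, the alkene and arenes are inert to the reagent, and no base is present to open ring C.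

**Step 7**
Reactants: 12 (S)-5,7-bis(tert-butyldimethylsilyloxy)-2-[4-(tert-butyldimethylsilyloxy)-3-methoxyphenyl]-8-(3-methylbut-2-en-1-yl)chroman-4-one
Product: 13 (S)-5,7-dihydroxy-2-(4-hydroxy-3-methoxyphenyl)-8-(3-methylbut-2-en-1-yl)chroman-4-one (CNP0266453.1)
Conditions: Bu4NF (3.3 equiv), AcOH (3.6 equiv), THF, 0 °C
Reagents that add atoms: none
Why: Fluoride-induced cleavage of aryl silyl ethers, driven by the Si–F bond; acetic acid protonates each phenoxide as it forms, so the retro-oxa-Michael opening that would racemise C2 is not triggered, and the prenyl group sees neither strong acid nor hydrogen.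

## Compound list

1 | 2,4,6-trihydroxybenzaldehyde | O=Cc1c(O)cc(O)cc1O | starting material
2 | prenyl bromide (1-bromo-3-methylbut-2-ene) | CC(C)=CCBr | starting material
3 | 2,4,6-trihydroxy-3-(3-methylbut-2-en-1-yl)benzaldehyde | O=Cc1c(O)cc(O)c(CC=C(C)C)c1O | intermediate
4 | 2-hydroxy-4,6-bis(tert-butyldimethylsilyloxy)-3-(3-methylbut-2-en-1-yl)benzaldehyde | O=Cc1c(O[Si](C)(C)C(C)(C)C)cc(O[Si](C)(C)C(C)(C)C)c(CC=C(C)C)c1O | intermediate
5 | 2-methoxy-4-vinylphenol | C=Cc1ccc(O)c(OC)c1 | starting material
6 | tert-butyl(2-methoxy-4-vinylphenoxy)dimethylsilane | C=Cc1ccc(O[Si](C)(C)C(C)(C)C)c(OC)c1 | intermediate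
7 | trimethyl orthoformate | COC(OC)OC | starting material
8 | 2-(dimethoxymethyl)-3,5-bis(tert-butyldimethylsilyloxy)-6-(3-methylbut-2-en-1-yl)phenol (formed in the flask) | COC(OC)c1c(O[Si](C)(C)C(C)(C)C)cc(O[Si](C)(C)C(C)(C)C)c(CC=C(C)C)c1O | intermediate
9 | 3,5-bis(tert-butyldimethylsilyloxy)-6-(methoxymethylidene)-2-(3-methylbut-2-en-1-yl)cyclohexa-2,4-dien-1-one (formed in the flask; reacts as its O-protonated oxocarbenium ion pair, exocyclic geometry not fixed) | COC=C1C(=O)C(CC=C(C)C)=C(O[Si](C)(C)C(C)(C)C)C=C1O[Si](C)(C)C(C)(C)C | intermediate
10 | (2S,4S)-5,7-bis(tert-butyldimethylsilyloxy)-2-[4-(tert-butyldimethylsilyloxy)-3-methoxyphenyl]-4-methoxy-8-(3-methylbut-2-en-1-yl)chromane | COc1cc([C@@H]2C[C@H](OC)c3c(O[Si](C)(C)C(C)(C)C)cc(O[Si](C)(C)C(C)(C)C)c(CC=C(C)C)c3O2)ccc1O[Si](C)(C)C(C)(C)C | intermediate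
11 | (2S)-5,7-bis(tert-butyldimethylsilyloxy)-2-[4-(tert-butyldimethylsilyloxy)-3-methoxyphenyl]-8-(3-methylbut-2-en-1-yl)chroman-4-ol, C4 epimers | COc1cc([C@@H]2CC(O)c3c(O[Si](C)(C)C(C)(C)C)cc(O[Si](C)(C)C(C)(C)C)c(CC=C(C)C)c3O2)ccc1O[Si](C)(C)C(C)(C)C | intermediate
12 | (S)-5,7-bis(tert-butyldimethylsilyloxy)-2-[4-(tert-butyldimethylsilyloxy)-3-methoxyphenyl]-8-(3-methylbut-2-en-1-yl)chroman-4-one | COc1cc([C@@H]2CC(=O)c3c(O[Si](C)(C)C(C)(C)C)cc(O[Si](C)(C)C(C)(C)C)c(CC=C(C)C)c3O2)ccc1O[Si](C)(C)C(C)(C)C | intermediate
13 | (S)-5,7-dihydroxy-2-(4-hydroxy-3-methoxyphenyl)-8-(3-methylbut-2-en-1-yl)chroman-4-one | COc1cc([C@@H]2CC(=O)c3c(O)cc(O)c(CC=C(C)C)c3O2)ccc1O | target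

## Step count and risk

Total: 7 steps. Longest linear sequence: 6 steps (1, 2, 4, 5, 6, 7); step 3 is a one-step side branch.

**Step 4 (key step, Proposed new method).**
- Most likely failure: poor facial selectivity at C2. The styrene has no site that binds the catalyst, and ring closure may occur after the ion pair has loosened. Reversible ionisation of C2–O1 under the acid could also erode whatever selectivity is reached.
- Secondary hazards: cationic oligomerisation of 6, Friedel–Crafts attack by ring A, and acid methanolysis of a silyl ether.
- Fallback (known chemistry), setting out from 4 with 6 and 7: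
  - Sc(OTf)3 (10 mol %) in CH2Cl2 at rt should give the racemic 4-methoxyflavan F1.
  - PPTS in wet THF converts it into the racemic flavan-4-ol F2, and buffered Dess–Martin oxidation gives the racemic silyl-protected flavanone F3.
  - Kinetic resolution by asymmetric transfer hydrogenation with RuCl[(R,R)-TsDPEN](p-cymene) and HCO2H–Et3N follows. By the usual facial preference of this catalyst family it should reduce the (2R)-ketone to the (2R,4R)-cis-flavan-4-ol F4 and leave the (2S)-ketone.
  - The route is rejoined at 12, at the cost of half the material.

**Step 5.**
- Most likely failure: the C4 cation is diverted from water capture into loss of a C3 proton (flav-3-ene formation) or into intermolecular attack on C6 of a second molecule, because the cation is long-lived and ring A is nucleophilic.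
- Fallback, setting out from 10: oxidative cleavage of the benzylic methyl ether with DDQ in CH2Cl2–pH 7 buffer. Hydride abstraction from C4 and collapse of the hemiacetal lead directly to 12, bypassing 11 and step 6. No new compound is formed on the way.

**Step 2.**
- Most likely failure: silylation of the wrong ortho hydroxyl or formation of an isomer mixture, because the two chelated hydroxyls differ only in their neighbour.
- Fallback, setting out from 1 (it also replaces the modest alkylation of step 1):
  - Bis-silylation of 1, whose ortho hydroxyls are equivalent, gives 2-hydroxy-4,6-bis(tert-butyldimethylsilyloxy)benzaldehyde F5.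
  - O-tert-prenylation with isobutyl 2-methylbut-3-en-2-yl carbonate F6 (made beforehand from 2-methylbut-3-en-2-ol and isobutyl chloroformate) under Pd(PPh3)4 in THF gives 2-(2-methylbut-3-en-2-yloxy)-4,6-bis(tert-butyldimethylsilyloxy)benzaldehyde F7.
  - Aromatic Claisen rearrangement in toluene at 110 °C moves the chain, with allylic inversion, to the only open ortho carbon.
  - The route is rejoined at 4 with the regiochemistry fixed by the rearrangement.

## Further compounds

F1 | step 4 | racemic 5,7-bis(tert-butyldimethylsilyloxy)-2-[4-(tert-butyldimethylsilyloxy)-3-methoxyphenyl]-4-methoxy-8-(3-methylbut-2-en-1-yl)chromane (C4 epimers not separated) | COc1cc(C2CC(OC)c3c(O[Si](C)(C)C(C)(C)C)cc(O[Si](C)(C)C(C)(C)C)c(CC=C(C)C)c3O2)ccc1O[Si](C)(C)C(C)(C)C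
F2 | step 4 | racemic 5,7-bis(tert-butyldimethylsilyloxy)-2-[4-(tert-butyldimethylsilyloxy)-3-methoxyphenyl]-8-(3-methylbut-2-en-1-yl)chroman-4-ol (C4 epimers) | COc1cc(C2CC(O)c3c(O[Si](C)(C)C(C)(C)C)cc(O[Si](C)(C)C(C)(C)C)c(CC=C(C)C)c3O2)ccc1O[Si](C)(C)C(C)(C)C
F3 | step 4 | racemic 5,7-bis(tert-butyldimethylsilyloxy)-2-[4-(tert-butyldimethylsilyloxy)-3-methoxyphenyl]-8-(3-methylbut-2-en-1-yl)chroman-4-one | COc1cc(C2CC(=O)c3c(O[Si](C)(C)C(C)(C)C)cc(O[Si](C)(C)C(C)(C)C)c(CC=C(C)C)c3O2)ccc1O[Si](C)(C)C(C)(C)C
F4 | step 4 | (2R,4R)-5,7-bis(tert-butyldimethylsilyloxy)-2-[4-(tert-butyldimethylsilyloxy)-3-methoxyphenyl]-8-(3-methylbut-2-en-1-yl)chroman-4-ol (2,4-cis) | COc1cc([C@H]2C[C@@H](O)c3c(O[Si](C)(C)C(C)(C)C)cc(O[Si](C)(C)C(C)(C)C)c(CC=C(C)C)c3O2)ccc1O[Si](C)(C)C(C)(C)C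
F0 | step 5 | none | none
F5 | step 2 | 2-hydroxy-4,6-bis(tert-butyldimethylsilyloxy)benzaldehyde | O=Cc1c(O)cc(O[Si](C)(C)C(C)(C)C)cc1O[Si](C)(C)C(C)(C)C
F6 | step 2 | isobutyl 2-methylbut-3-en-2-yl carbonate | CC(C)COC(=O)OC(C)(C)C=C
F7 | step 2 | 2-(2-methylbut-3-en-2-yloxy)-4,6-bis(tert-butyldimethylsilyloxy)benzaldehyde | O=Cc1c(OC(C)(C)C=C)cc(O[Si](C)(C)C(C)(C)C)cc1O[Si](C)(C)C(C)(C)C
A1 | alternative 1 | (S)-2-[3-methoxy-4-(methoxymethoxy)phenyl]-5-(phenylsulfinyl)-2,3-dihydro-4H-pyran-4-one (configuration at sulfur not defined) | COc1cc([C@@H]2CC(=O)C(S(=O)c3ccccc3)=CO2)ccc1OCOC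
A2 | alternative 1 | 1-methoxy-7-methyl-1,3-bis(trimethylsilyloxy)octa-1,3,6-triene | COC(O[Si](C)(C)C)=CC(O[Si](C)(C)C)=CCC=C(C)C
A3 | alternative 1 | (S)-5,7-dihydroxy-2-[3-methoxy-4-(methoxymethoxy)phenyl]-8-(3-methylbut-2-en-1-yl)chroman-4-one | COc1cc([C@@H]2CC(=O)c3c(O)cc(O)c(CC=C(C)C)c3O2)ccc1OCOC
A4 | alternative 2 | 2-diazo-1-{4,6-bis(tert-butyldimethylsilyloxy)-2-[4-(tert-butyldimethylsilyloxy)-3-methoxybenzyloxy]-3-(3-methylbut-2-en-1-yl)phenyl}ethanone | COc1cc(COc2c(CC=C(C)C)c(O[Si](C)(C)C(C)(C)C)cc(O[Si](C)(C)C(C)(C)C)c2C(=O)C=[N+]=[N-])ccc1O[Si](C)(C)C(C)(C)C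
A5 | alternative 2 | (S)-5,7-bis(tert-butyldimethylsilyloxy)-2-[4-(tert-butyldimethylsilyloxy)-3-methoxyphenyl]-8-(3-methylbut-2-en-1-yl)chroman-4-one | COc1cc([C@@H]2CC(=O)c3c(O[Si](C)(C)C(C)(C)C)cc(O[Si](C)(C)C(C)(C)C)c(CC=C(C)C)c3O2)ccc1O[Si](C)(C)C(C)(C)C
A6 | alternative 3 | 2-iodo-3,5-bis(methoxymethoxy)-6-(3-methylbut-2-en-1-yl)phenol | Oc1c(I)c(OCOC)cc(OCOC)c1CC=C(C)C
A7 | alternative 3 | carbon monoxide | [C-]#[O+]
A8 | alternative 3 | 4-ethynyl-2-methoxy-1-(methoxymethoxy)benzene | C#Cc1ccc(OCOC)c(OC)c1
A9 | alternative 3 | 5,7-bis(methoxymethoxy)-2-[3-methoxy-4-(methoxymethoxy)phenyl]-8-(3-methylbut-2-en-1-yl)chromen-4-one | COc1cc(-c2cc(=O)c3c(OCOC)cc(OCOC)c(CC=C(C)C)c3o2)ccc1OCOC
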